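I had 3 questions on two flasks, elm and maple, which differ in their charge of transfer agent.

- elm: free monomer 0.27 M; transfer agent 8.10 mM; pre-initiator 2.7 mM; time 4.0 min
- maple: free monomer 0.27 M; transfer agent 25.0 mM; pre-initiator 2.7 mM; time 4.0 min

- which of the two ends with the longer chains by the average number of monomer units in a chain (chains begun, living or dead) ("neither" if they lie within 10%) (elm / maple / neither)
- average number of monomer units in a chain (chains begun, living or dead) at the end, elm
- average number of monomer units in a chain (chains begun, living or dead) at the end, maple

    free monomer + initiator → living end + monomer in chains (k1 = 0.11 M⁻¹ s⁻¹)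
    free monomer + living end → monomer in chains + living end, rate k2*[living end]*[free monomer] (k2 = 6.8 M⁻¹ s⁻¹)
    living end + transfer agent → dead chain (k3 = 0.75 M⁻¹ s⁻¹)
    living end + monomer in chains → dead end (k4 = 0.0048 M⁻¹ s⁻¹)
    pre-initiator → initiator (k5 = 0.0013 s⁻¹)

In elm the half-life of initiator at the charged amounts, 0.39 min, is much shorter than that of pre-initiator, 8.9 min, so I treated each release as a chain begun, and held the release at its starting rate, 0.211 mM min⁻¹, in both flasks. By the transfer step, a living end lasts on average the inverse of the transfer constant times c(transfer agent): 2.74 min in elm and 0.889 min in maple. In that time it adds 302 units in elm and 97.9 in maple at the charged c(free monomer): this is the growth per life, the kinetic chain length.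

Chains begin throughout the run, so I replaced their unfinished lives by the mean over starting times, 0.474 of a life in elm and 0.780 in maple. I also replaced the c(free monomer) curve by its mean, 82.0% of the charge in elm and 89.4% in maple. The product gave 68.3 for maple and 117 for elm, so elm came out longer than maple.

The forecast chose elm, with 114 (100 to 130) for elm and 68 (58 to 78) for maple, on the ground that “the threefold higher level in maple holds fewer living ends”.

The simulation gave elm: 119 in elm and 70.1 in maple, or 0.394 and 0.716 of the growth per life, against my 0.389 and 0.697. My mean ran low in elm: the charge and the end reading there give 86.5%, more than my 82.0%.

Neither flask had come to rest at 4.00 min: elm held 73% of its free monomer and maple 84%. At 40.0 min these stood at 6.51% and 38.0%, and the averages at 102 and 65.2.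

In the neighbour, elm with 0.16 M of free monomer, the growth per life falls to 179; in my reckoning the lifetime and both shares stay as in elm, which gives 69.6. The simulation gave 69.5.

All constants are invented, and the outcome is calculated.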